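The pitfall in this charge is to read 1.02 equivalents of second end groups to first end groups as enough, although third end groups stand in the flask at the same charge and may compete for them. The next run must therefore decide between waiting longer and charging more second end groups.

all flasks: first end groups 0.68 M (fed, over 25 s); second end groups 0.694 M

| charge | third end groups | protic impurity | remark | time |
|---|---|---|---|---|
| blue | 0.68 M | 0.34 M | the very flask that is asked about, followed so far; the fed solution adds 0.10 times the starting volume |  |
| green | 0.68 M | 0.23 M | run made earlier; the fed solution adds 0.10 times the starting volume |  |
| flask | 0.680 M | 0.340 M | the fed solution adds 0.10 times the starting volume | 4.0 min |

- blue (time / s: first end groups / %, over-reaction product / %, links / %): 10.0: 35, 2, 6; 15.0: 53, 0, 3; 20.0: 71, 0, 7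
- green (time / min: first end groups / %, over-reaction product / %, links / %): 0.250: 55, 0, 5; 0.500: 83, 1, 11; 1.33: 61, 13, 21; 3.00: 43, 37, 13

(readings scatter by 1.5 percentage points)

- every charge counts on the volume at the start, and the solution that is fed holds the whole dose
- percentages count the whole charge, also what has not yet gone in

- the largest share of what was charged as first end groups, at 4.0 min belongs to (links / first end groups / over-reaction product)
- the largest share itself, whichever of these holds it, in percent of the first end groups charged

The symmetric case serves as the zero of the scale. If first and third end groups took second end groups at equal odds, each would react to the same fraction of its charge, and this even share, the second end groups charged divided by the first and third end groups charged together, is 51.0%. Second end groups would then be a shared limiting reagent, since 0.694 M stands below the 1.36 M of the two competitors.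

That competition is an assumption of this reckoning, but the green run, with the same even share, reads links and over-reaction product together at 50.0% at 3.00 min, close to it, each reading carrying 1.5 percentage points. The reckoning therefore commits the flask asked about to about the even share in these two forms at 4.0 min. With links taken at green's last 13%, over-reaction product comes to about 38.0%. But the green run still reads 43% of first end groups at 3.00 min, and its readings stop there, so they do not show whether these two forms halt at the even share, and the next run should hold the charges and be read on past 4.0 min before second end groups are changed.

The forecast, higher than this reckoning, names over-reaction product at 45%, for the case that the impurity's effect is “neutral or mildly accelerating”. The flask gives over-reaction product with 43.4%, the largest share, beside 33.8% of first end groups and 8.25% of links.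

    first end groups + second end groups → links (k = 0.0170 /M/s)
    second end groups + third end groups → links of the second sort (k = 0.0130 /M/s)
    first end groups + protic impurity → quenched substrate (k = 0.00460 /M/s)
    links → over-reaction product (k = 0.0130 /s)
    2 third end groups → homo dimer (k = 0.00800 /M/s)

This flask has not come to rest at 4.0 min, for 13% of its second end groups still stand. At 40.0 min they are down to 0.252% and links to 0.0127%, while over-reaction product holds 61.1%, 10 points above the even share. Waiting thus adds 18 points to over-reaction product, and quenched substrate reaches 33.4%. The neighbour charged with 1.7 M of second end groups has an even share of 125%, and at 4.0 min it holds 77.2% of over-reaction product and 4.29% of first end groups.

The earlier runs and the new flask come from a simulation for an exercise; scatter was added.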